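**Plan**
- Retrosynthesis cuts, in order: the C5–vinyl bond (Heck coupling with acrylic acid), the O1–C2 ether bond of dihydrofuran ring B, and the bond between the future C2 and C3, traced back to the C=C of a 2,3-diarylacrylic acid (Perkin condensation).
- Enabling feature: C2 of ring B (O1, C2, C3, C3a, C7a) is benzylic to syringyl ring C. The free para-hydroxyl of ring C lets the C2 methylene be oxidized to a para-quinone methide, which the ring A phenol oxygen (the future O1) captures.
- Forward: a ring A arylacetic acid (from 5-bromo-o-vanillin) and O-benzyl syringaldehyde are joined to the diarylacrylic acid. Hydrogenation, reduction and debenzylation give an open-chain 2,3-diarylpropanol. Ring B is closed last, then the acrylic acid is attached.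
- Stereochemistry: C3 comes from iridium-catalysed asymmetric hydrogenation; C2 is set trans to C3 during the reversible ring closure; the E alkene comes from the Heck reaction.

Key step: step 10

Assumption: the sense of induction of the spiro phosphine-oxazoline iridium catalyst with this ortho-substituted alpha-aryl substrate is fixed by a pilot run, and the ligand enantiomer that delivers the 2R acid is used (SIPHOX = 7-[bis(3,5-di-tert-butylphenyl)phosphino]-7'-(4-benzyl-4,5-dihydrooxazol-2-yl)-1,1'-spirobiindane).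

**Step 1**
Reactants: 1 5-bromo-2-hydroxy-3-methoxybenzaldehyde
Product: 2 2-(benzyloxy)-5-bromo-3-methoxybenzaldehyde
Conditions: BnBr (1.2 equiv), K2CO3 (2 equiv), DMF, 60 °C
Reagents that add atoms: benzyl bromide, BrCc1ccccc1
Why: Williamson O-alkylation of the acidic ortho-formyl phenol is routine and installs an ether that should survive base, aqueous acid, borane and homogeneous hydrogenation yet can be cleaved later without touching the aryl bromide.

**Step 2**
Reactants: 2 2-(benzyloxy)-5-bromo-3-methoxybenzaldehyde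
Product: 3 2-(benzyloxy)-5-bromo-1-methoxy-3-(2-methoxyethenyl)benzene (E/Z mixture)
Conditions: Ph3P(CH2OMe)Cl (1.4 equiv), KOtBu (1.35 equiv), THF, 0 °C → rt
Reagents that add atoms: (methoxymethyl)triphenylphosphonium chloride, COC[P+](c1ccccc1)(c1ccccc1)c1ccccc1.[Cl-]
Why: Wittig methoxymethylenation of an aromatic aldehyde is a standard one-carbon homologation, and the alkene geometry is irrelevant because both isomers hydrolyse to the same aldehyde.

**Step 3**
Reactants: 3 2-(benzyloxy)-5-bromo-1-methoxy-3-(2-methoxyethenyl)benzene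
Product: 4 2-[2-(benzyloxy)-5-bromo-3-methoxyphenyl]acetaldehyde
Conditions: 3 M aq. HCl, THF, 50 °C
Reagents that add atoms: water, O
Why: Acid-catalysed enol ether hydrolysis (C-protonation, hydration of the oxocarbenium ion, loss of methanol) should unmask the arylacetaldehyde, which is carried on crude because such aldehydes self-condense on storage.

**Step 4**
Reactants: 4 2-[2-(benzyloxy)-5-bromo-3-methoxyphenyl]acetaldehyde
Product: 5 2-[2-(benzyloxy)-5-bromo-3-methoxyphenyl]acetic acid
Conditions: NaClO2, NaH2PO4, 2-methyl-2-butene, t-BuOH/H2O, 0 °C → rt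
Reagents that add atoms: sodium chlorite, [Na+].[O-]Cl=O
Why: Pinnick oxidation converts the enolizable aldehyde to the acid under buffered conditions, with 2-methyl-2-butene scavenging hypochlorous acid so that the electron-rich ring is not chlorinated.

**Step 5**
Reactants: 6 syringaldehyde
Product: 7 4-(benzyloxy)-3,5-dimethoxybenzaldehyde
Conditions: BnBr (1.2 equiv), K2CO3 (2 equiv), DMF, 60 °C
Reagents that add atoms: benzyl bromide, BrCc1ccccc1
Why: Williamson benzylation of the para-formyl phenol masks the ring C hydroxyl with the same group as on ring A, so that a single later operation frees both phenols.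

**Step 6**
Reactants: 5 2-[2-(benzyloxy)-5-bromo-3-methoxyphenyl]acetic acid; 7 4-(benzyloxy)-3,5-dimethoxybenzaldehyde
Product: 10 (E)-2-[2-(benzyloxy)-5-bromo-3-methoxyphenyl]-3-[4-(benzyloxy)-3,5-dimethoxyphenyl]prop-2-enoic acid, via arylacetic acetic anhydride 8 (not isolated), via diarylacrylic acetic anhydride 9 (not isolated)
Conditions: Ac2O (4 equiv), Et3N (2.5 equiv), 110 °C; then H2O, 90 °C; aq. HCl
Reagents that add atoms: none
Why: Perkin condensation in its Oglialoro form, in which mixed anhydride 8 is enolized by Et3N, adds to the aldehyde and loses acetate, and hydrolysis of anhydride 9 should leave the E acid with the two aryl groups cis, the usual outcome for 2,3-diarylacrylic acids.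

**Step 7**
Reactants: 10 (E)-2-[2-(benzyloxy)-5-bromo-3-methoxyphenyl]-3-[4-(benzyloxy)-3,5-dimethoxyphenyl]prop-2-enoic acid
Product: 11 (2R)-2-[2-(benzyloxy)-5-bromo-3-methoxyphenyl]-3-[4-(benzyloxy)-3,5-dimethoxyphenyl]propanoic acid
Conditions: H2 (6 atm), [Ir(cod)(SIPHOX)][B(3,5-(CF3)2C6H3)4] (1 mol %), Et3N (0.5 equiv), MeOH, 45 °C
Reagents that add atoms: none
Why: Carboxylate-directed iridium-catalysed asymmetric hydrogenation of an (E)-alpha-aryl cinnamic acid, in which the chiral pocket around the metal-bound carboxylate selects the alkene face that receives H2 and so sets the alpha carbon (future C3) as R, while the aryl bromide and benzyl ethers are inert to this homogeneous catalyst.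

**Step 8**
Reactants: 11 (2R)-2-[2-(benzyloxy)-5-bromo-3-methoxyphenyl]-3-[4-(benzyloxy)-3,5-dimethoxyphenyl]propanoic acid
Product: 12 (2R)-2-[2-(benzyloxy)-5-bromo-3-methoxyphenyl]-3-[4-(benzyloxy)-3,5-dimethoxyphenyl]propan-1-ol
Conditions: BH3·THF (2.5 equiv), THF, 0 °C → rt; MeOH quench
Reagents that add atoms: none
Why: Borane reduction of a carboxylic acid proceeds through the acyloxyborane without touching the aryl bromide or benzyl ethers and without enolizing the alpha stereocentre.

**Step 9**
Reactants: 12 (2R)-2-[2-(benzyloxy)-5-bromo-3-methoxyphenyl]-3-[4-(benzyloxy)-3,5-dimethoxyphenyl]propan-1-ol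
Product: 13 4-bromo-2-[(2R)-1-hydroxy-3-(4-hydroxy-3,5-dimethoxyphenyl)propan-2-yl]-6-methoxyphenol
Conditions: BCl3 (5 equiv), C6HMe5 (6 equiv), CH2Cl2, −78 °C; MeOH quench
Reagents that add atoms: none
Why: Lewis-acid debenzylation with BCl3 and pentamethylbenzene as benzyl cation scavenger should cleave both aryl benzyl ethers at low temperature while leaving the methyl ethers, the C–Br bond and the stereocentre intact, where hydrogenolysis would endanger the bromide.

**Step 10**
Reactants: 13 4-bromo-2-[(2R)-1-hydroxy-3-(4-hydroxy-3,5-dimethoxyphenyl)propan-2-yl]-6-methoxyphenol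
Product: 15 4-[(2S,3R)-5-bromo-3-(hydroxymethyl)-7-methoxy-2,3-dihydro-1-benzofuran-2-yl]-2,6-dimethoxyphenol, via para-quinone methide 14 (not isolated)
Conditions: DDQ (1.05 equiv), CH2Cl2/1,4-dioxane (4:1), 0 °C → rt
Reagents that add atoms: none
Why: DDQ removes hydride from the CH2 para to the ring C hydroxyl, the most electron-rich benzylic C–H, and loss of the phenolic proton gives para-quinone methide 14; the ring A phenol oxygen then adds to the exocyclic methide carbon, rearomatizing ring C and forming O1–C2. The closest known reaction type is the DDQ oxidative cyclization of diarylalkanes carrying a 4-hydroxyaryl and a 2-hydroxyaryl group (flavan formation) through para-quinone methides. Ring B closes in a 5-exo-trig oxa-Michael mode, the primary alcohol being able to reach the methide carbon only through an oxetane. C2 is controlled by the existing C3 centre, since both the transition state and the product prefer ring C anti to CH2OH, and because the aryl ether can reionize to 14 the closure is reversible and should converge on the trans (2S,3R) isomer. The step needs oxidation of the syringyl methylene in preference to the ring A benzylic C3–H and to the product; the two methoxy groups flanking the ring C hydroxyl make that ring the easiest to oxidize, ring A is deactivated by bromine, and one equivalent of DDQ at low temperature limits further dehydrogenation.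

**Step 11**
Reactants: 15 4-[(2S,3R)-5-bromo-3-(hydroxymethyl)-7-methoxy-2,3-dihydro-1-benzofuran-2-yl]-2,6-dimethoxyphenol; 16 acrylic acid
Product: 17 (2E)-3-[(2S,3R)-2-(4-hydroxy-3,5-dimethoxyphenyl)-3-(hydroxymethyl)-7-methoxy-2,3-dihydro-1-benzofuran-5-yl]prop-2-enoic acid
Conditions: Pd(OAc)2 (5 mol %), P(o-tol)3 (12 mol %), Et3N (4 equiv), DMF, 100 °C, Ar; aq. HCl work-up
Reagents that add atoms: none
Why: Mizoroki–Heck reaction, in which oxidative addition of the aryl bromide to zerovalent palladium, syn insertion of acrylic acid and syn beta-hydride elimination should give the E cinnamic acid under conditions established for bromophenols and free acrylic acid, the two stereocentres not being involved.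

**Compound list**
1 | 5-bromo-2-hydroxy-3-methoxybenzaldehyde | COc1cc(Br)cc(C=O)c1O | starting material
2 | 2-(benzyloxy)-5-bromo-3-methoxybenzaldehyde | COc1cc(Br)cc(C=O)c1OCc1ccccc1 | intermediate
3 | 2-(benzyloxy)-5-bromo-1-methoxy-3-(2-methoxyethenyl)benzene (E/Z mixture) | COC=Cc1cc(Br)cc(OC)c1OCc1ccccc1 | intermediate
4 | 2-[2-(benzyloxy)-5-bromo-3-methoxyphenyl]acetaldehyde | COc1cc(Br)cc(CC=O)c1OCc1ccccc1 | intermediate
5 | 2-[2-(benzyloxy)-5-bromo-3-methoxyphenyl]acetic acid | COc1cc(Br)cc(CC(=O)O)c1OCc1ccccc1 | intermediate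
6 | syringaldehyde (4-hydroxy-3,5-dimethoxybenzaldehyde) | COc1cc(C=O)cc(OC)c1O | starting material
7 | 4-(benzyloxy)-3,5-dimethoxybenzaldehyde | COc1cc(C=O)cc(OC)c1OCc1ccccc1 | intermediate
8 | acetic [2-(benzyloxy)-5-bromo-3-methoxyphenyl]acetic anhydride (not isolated) | COc1cc(Br)cc(CC(=O)OC(C)=O)c1OCc1ccccc1 | intermediate
9 | acetic (E)-2-[2-(benzyloxy)-5-bromo-3-methoxyphenyl]-3-[4-(benzyloxy)-3,5-dimethoxyphenyl]prop-2-enoic anhydride (not isolated) | CC(=O)OC(=O)/C(=C/c1cc(OC)c(OCc2ccccc2)c(OC)c1)c1cc(Br)cc(OC)c1OCc1ccccc1 | intermediate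
10 | (E)-2-[2-(benzyloxy)-5-bromo-3-methoxyphenyl]-3-[4-(benzyloxy)-3,5-dimethoxyphenyl]prop-2-enoic acid | OC(=O)/C(=C/c1cc(OC)c(OCc2ccccc2)c(OC)c1)c1cc(Br)cc(OC)c1OCc1ccccc1 | intermediate
11 | (2R)-2-[2-(benzyloxy)-5-bromo-3-methoxyphenyl]-3-[4-(benzyloxy)-3,5-dimethoxyphenyl]propanoic acid | COc1cc(C[C@@H](C(=O)O)c2cc(Br)cc(OC)c2OCc2ccccc2)cc(OC)c1OCc1ccccc1 | intermediate
12 | (2R)-2-[2-(benzyloxy)-5-bromo-3-methoxyphenyl]-3-[4-(benzyloxy)-3,5-dimethoxyphenyl]propan-1-ol | COc1cc(C[C@@H](CO)c2cc(Br)cc(OC)c2OCc2ccccc2)cc(OC)c1OCc1ccccc1 | intermediate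
13 | 4-bromo-2-[(2R)-1-hydroxy-3-(4-hydroxy-3,5-dimethoxyphenyl)propan-2-yl]-6-methoxyphenol | COc1cc(C[C@@H](CO)c2cc(Br)cc(OC)c2O)cc(OC)c1O | intermediate
14 | 4-[(2R)-2-(5-bromo-2-hydroxy-3-methoxyphenyl)-3-hydroxypropylidene]-2,6-dimethoxycyclohexa-2,5-dien-1-one (not isolated) | COC1=CC(=C[C@@H](CO)c2cc(Br)cc(OC)c2O)C=C(OC)C1=O | intermediate
15 | 4-[(2S,3R)-5-bromo-3-(hydroxymethyl)-7-methoxy-2,3-dihydro-1-benzofuran-2-yl]-2,6-dimethoxyphenol | COc1cc([C@H]2Oc3c(OC)cc(Br)cc3[C@@H]2CO)cc(OC)c1O | intermediate
16 | acrylic acid | C=CC(=O)O | starting material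
17 | (2E)-3-[(2S,3R)-2-(4-hydroxy-3,5-dimethoxyphenyl)-3-(hydroxymethyl)-7-methoxy-2,3-dihydro-1-benzofuran-5-yl]prop-2-enoic acid | COc1cc([C@H]2Oc3c(OC)cc(/C=C/C(=O)O)cc3[C@@H]2CO)cc(OC)c1O | target

**Step count**
Total: 11 steps. Longest linear sequence: 10 steps (steps 1–4 and 6–11, from compound 1).

**Steps most likely to fail**

Step 10. The cyclized phenol may be dehydrogenated further by DDQ towards the benzofuran, or the quinone methide may tautomerize to the stilbene before ring closure, which would erase the C3 centre. The fallback sets out from 13 and separates oxidation from ring closure. DDQ (1.0 equiv) in MeOH/CH2Cl2 at 0 °C lets the solvent intercept quinone methide 14 intermolecularly, giving 4-bromo-2-[(2R)-1-hydroxy-3-(4-hydroxy-3,5-dimethoxyphenyl)-3-methoxypropan-2-yl]-6-methoxyphenol F1 as a mixture of epimers at the new benzylic carbon. After removal of the oxidant, catalytic p-TsOH in CH2Cl2 at rt ionizes the benzylic methyl ether to the para-hydroxybenzyl cation. The ring A phenol captures it under thermodynamic control (the classical acid-mediated phenylcoumaran closure), which should favour the trans isomer. The route is rejoined at 15.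

Step 7. The twisted, ortho-disubstituted alpha-aryl group may slow the hydrogenation or weaken facial discrimination, giving incomplete conversion or low enantiomeric purity. The fallback sets out from 5 and 7 and builds the stereocentre by auxiliary-controlled alkylation.
- Acid 5 is activated with pivaloyl chloride/Et3N as 2,2-dimethylpropanoic [2-(benzyloxy)-5-bromo-3-methoxyphenyl]acetic anhydride F2, which acylates lithiated (R)-4-benzyl-1,3-oxazolidin-2-one to give (4R)-4-benzyl-3-{[2-(benzyloxy)-5-bromo-3-methoxyphenyl]acetyl}-1,3-oxazolidin-2-one F3.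
- Aldehyde 7 is reduced (NaBH4, MeOH) to [4-(benzyloxy)-3,5-dimethoxyphenyl]methanol F4 and brominated (PBr3, CH2Cl2, 0 °C) to 2-(benzyloxy)-5-(bromomethyl)-1,3-dimethoxybenzene F5.
- The sodium Z-enolate of F3 (NaHMDS, THF, −78 °C) is alkylated by F5 on the face anti to the auxiliary benzyl group (Evans alkylation), which should give (4R)-4-benzyl-3-{(2R)-2-[2-(benzyloxy)-5-bromo-3-methoxyphenyl]-3-[4-(benzyloxy)-3,5-dimethoxyphenyl]propanoyl}-1,3-oxazolidin-2-one F6.
- LiBH4 (THF, trace H2O, 0 °C) removes the auxiliary reductively and rejoins the route at 12, bypassing steps 6–8.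

Step 11. Oxidative addition to the electron-rich bromide may be slow and the catalyst may decompose, or the para-hydroxybenzyl aryl ether may open under base at 100 °C and erode the C2/C3 configuration. The fallback sets out from 15 and uses a lower-temperature cross-coupling in place of the Heck reaction. Suzuki–Miyaura coupling with ethyl (2E)-3-(4,4,5,5-tetramethyl-1,3,2-dioxaborolan-2-yl)prop-2-enoate (Pd(OAc)2, SPhos, K3PO4, THF/H2O, 40 °C) should give ethyl (2E)-3-[(2S,3R)-2-(4-hydroxy-3,5-dimethoxyphenyl)-3-(hydroxymethyl)-7-methoxy-2,3-dihydro-1-benzofuran-5-yl]prop-2-enoate F7, the E geometry coming from the boronate. Saponification (LiOH, THF/H2O, rt) and acidification rejoin the route at 17.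

**Further compounds**
F1 | step 10 | 4-bromo-2-[(2R)-1-hydroxy-3-(4-hydroxy-3,5-dimethoxyphenyl)-3-methoxypropan-2-yl]-6-methoxyphenol (epimers at the methoxy-bearing carbon) | COc1cc(C(OC)[C@@H](CO)c2cc(Br)cc(OC)c2O)cc(OC)c1O
F2 | step 7 | 2,2-dimethylpropanoic [2-(benzyloxy)-5-bromo-3-methoxyphenyl]acetic anhydride | COc1cc(Br)cc(CC(=O)OC(=O)C(C)(C)C)c1OCc1ccccc1
F3 | step 7 | (4R)-4-benzyl-3-{[2-(benzyloxy)-5-bromo-3-methoxyphenyl]acetyl}-1,3-oxazolidin-2-one | COc1cc(Br)cc(CC(=O)N2[C@H](Cc3ccccc3)COC2=O)c1OCc1ccccc1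
F4 | step 7 | [4-(benzyloxy)-3,5-dimethoxyphenyl]methanol | COc1cc(CO)cc(OC)c1OCc1ccccc1
F5 | step 7 | 2-(benzyloxy)-5-(bromomethyl)-1,3-dimethoxybenzene | COc1cc(CBr)cc(OC)c1OCc1ccccc1
F6 | step 7 | (4R)-4-benzyl-3-{(2R)-2-[2-(benzyloxy)-5-bromo-3-methoxyphenyl]-3-[4-(benzyloxy)-3,5-dimethoxyphenyl]propanoyl}-1,3-oxazolidin-2-one | COc1cc(C[C@@H](C(=O)N2[C@H](Cc3ccccc3)COC2=O)c2cc(Br)cc(OC)c2OCc2ccccc2)cc(OC)c1OCc1ccccc1
F7 | step 11 | ethyl (2E)-3-[(2S,3R)-2-(4-hydroxy-3,5-dimethoxyphenyl)-3-(hydroxymethyl)-7-methoxy-2,3-dihydro-1-benzofuran-5-yl]prop-2-enoate | COc1cc([C@H]2Oc3c(OC)cc(/C=C/C(=O)OCC)cc3[C@@H]2CO)cc(OC)c1O
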